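**Assumption:** the Rh/diene catalyst in step 11 is taken to discriminate the chromone C2=C3 faces as it does those of 2-cyclohexenone ((S,S)-Ph-bod* → 2S); if a first run shows the opposite sense, the mirror-image diene is used.

## Retrosynthetic overview

1. The B ring is attached last: 29 ⇐ chromone 24 + (2-hydroxyphenyl)boronic acid 28 by catalyst-controlled asymmetric 1,4-arylation, which sets C2 (S).
2. The pyranone (C ring) ⇐ aryl methyl ketone 22 + one carbon from DMF acetal; 22 ⇐ lavandulyl arene 18 by ortho-lithiation and acetylation.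
3. The lavandulyl chain ⇐ three 1,2-shifts from boron to carbon: aryl→CH2 (gives 8), benzyl→lithiated carbenoid carbon with inversion (gives 13, sets the side-chain R centre), alkyl→isopropenyl carbon (gives 18).
4. The A ring ⇐ resorcinol 1: MOM ethers, Ir C–H borylation/oxidation for the third oxygen, O-methylation.
5. Ring order: A (from resorcinol) → C (step 9) → B joined (step 11).

## Route

**Step 1**
Reactants: 1 resorcinol
Product: 2 1,3-bis(methoxymethoxy)benzene
Conditions: NaH, MOMCl, DMF, 0 °C → rt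
Reagents that add atoms: chloromethyl methyl ether (MOMCl) COCCl
Why: Williamson-type O-alkylation of both phenoxides gives the bis-MOM ether, whose acetal oxygens later direct both lithiations.

**Step 2**
Reactants: 2 1,3-bis(methoxymethoxy)benzene
Product: 4 3,5-bis(methoxymethoxy)phenol, via aryl pinacol boronate 3 (not isolated)
Conditions: [Ir(OMe)(cod)]2 (1.5 mol %), dtbpy (3 mol %), B2pin2 (0.6 equiv), THF, 80 °C; then Oxone, acetone/H2O, rt, 10 min
Reagents that add atoms: potassium peroxymonosulfate (active part of Oxone) [K+].[O-]S(=O)(=O)OO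
Why: Sterically controlled Ir-catalysed C–H borylation reaches only the C–H meta to both ethers (C5), and one-pot oxidation of the C–B bond gives the phenol.

**Step 3**
Reactants: 4 3,5-bis(methoxymethoxy)phenol
Product: 5 1-methoxy-3,5-bis(methoxymethoxy)benzene
Conditions: MeI, K2CO3, acetone, 56 °C
Reagents that add atoms: iodomethane CI
Why: Williamson O-methylation of the only free phenol installs the future 5-OMe.

**Step 4**
Reactants: 5 1-methoxy-3,5-bis(methoxymethoxy)benzene
Product: 8 2-{[4-methoxy-2,6-bis(methoxymethoxy)phenyl]methyl}-4,4,5,5-tetramethyl-1,3,2-dioxaborolane, via aryllithium 6 (not isolated), via bromomethyl borate complex 7 (not isolated)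
Conditions: n-BuLi, THF, 0 °C, 1 h; BrCH2Bpin, −78 °C → rt
Reagents that add atoms: 2-(bromomethyl)-4,4,5,5-tetramethyl-1,3,2-dioxaborolane BrCB1OC(C)(C)C(C)(C)O1
Why: Directed ortho-metalation occurs at the C–H flanked by the two MOM ethers (stronger directors than OMe), and the aryl group then undergoes a Matteson-type 1,2-shift from boron to CH2 with loss of bromide.

**Step 5**
Reactants: 9 4-methylpent-3-en-1-ol
Product: 10 4-methylpent-3-en-1-yl 2,4,6-triisopropylbenzoate
Conditions: NaH, THF, 0 °C; 2,4,6-triisopropylbenzoyl chloride (TIBCl), 60 °C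
Reagents that add atoms: 2,4,6-triisopropylbenzoyl chloride CC(C)c1cc(C(C)C)c(C(Cl)=O)c(C(C)C)c1
Why: O-acylation gives the hindered benzoate that serves as directing and leaving group for the Hoppe-type lithiation.

**Step 6**
Reactants: 10 4-methylpent-3-en-1-yl 2,4,6-triisopropylbenzoate; 8 2-{[4-methoxy-2,6-bis(methoxymethoxy)phenyl]methyl}-4,4,5,5-tetramethyl-1,3,2-dioxaborolane
Product: 13 2-[(2R)-1-[4-methoxy-2,6-bis(methoxymethoxy)phenyl]-5-methylhex-4-en-2-yl]-4,4,5,5-tetramethyl-1,3,2-dioxaborolane, via lithiated benzoate 11 (not isolated), via boronate complex 12 (not isolated)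
Conditions: s-BuLi, (−)-sparteine, Et2O, −78 °C, 5 h; 8, −78 °C, 1 h; then 35 °C, 12 h; H2O work-up
Reagents that add atoms: none
Why: Hoppe–Aggarwal lithiation–borylation: (−)-sparteine/s-BuLi removes the pro-S α-hydrogen, the (S)-carbenoid is borylated with retention, and the benzyl group makes a stereospecific 1,2-shift from boron to carbon with inversion as the benzoate leaves, giving the R centre.

**Step 7**
Reactants: 13 2-[(2R)-1-[4-methoxy-2,6-bis(methoxymethoxy)phenyl]-5-methylhex-4-en-2-yl]-4,4,5,5-tetramethyl-1,3,2-dioxaborolane; 14 2-bromopropene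
Product: 18 5-methoxy-1,3-bis(methoxymethoxy)-2-[(2R)-5-methyl-2-(prop-1-en-2-yl)hex-4-en-1-yl]benzene, via isopropenyllithium 15 (not isolated), via alkenyl boronate complex 16 (not isolated), via iodoalkyl boronic ester 17 (not isolated)
Conditions: 14, t-BuLi, THF, −78 °C; 13, −78 °C; I2, MeOH/THF, −78 °C; NaOMe, MeOH, −78 °C → rt
Reagents that add atoms: none
Why: Zweifel olefination: iodine activates the alkenyl boronate, the secondary alkyl group shifts 1,2 from boron to carbon with retention, and methoxide-induced anti elimination of B and I gives the isopropenyl group, so the R centre is kept.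

**Step 8**
Reactants: 18 5-methoxy-1,3-bis(methoxymethoxy)-2-[(2R)-5-methyl-2-(prop-1-en-2-yl)hex-4-en-1-yl]benzene; 19 N-methoxy-N-methylacetamide
Product: 22 1-{6-methoxy-2,4-bis(methoxymethoxy)-3-[(2R)-5-methyl-2-(prop-1-en-2-yl)hex-4-en-1-yl]phenyl}ethan-1-one, via aryllithium 20 (not isolated), via tetrahedral lithium adduct 21 (not isolated)
Conditions: n-BuLi, THF, 0 °C, 1 h; 19, −78 °C → rt; H2O
Reagents that add atoms: none
Why: Directed ortho-metalation at either of the two equivalent C–H positions flanked by OMOM and OMe, then Weinreb ketone synthesis, whose chelated adduct prevents over-addition.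

**Step 9**
Reactants: 22 1-{6-methoxy-2,4-bis(methoxymethoxy)-3-[(2R)-5-methyl-2-(prop-1-en-2-yl)hex-4-en-1-yl]phenyl}ethan-1-one
Product: 24 7-hydroxy-5-methoxy-8-[(2R)-5-methyl-2-(prop-1-en-2-yl)hex-4-en-1-yl]-4H-chromen-4-one, via enaminone 23 (not isolated)
Conditions: Me2NCH(OMe)2, toluene, 100 °C; then 3 M HCl, MeOH, 45 °C
Reagents that add atoms: N,N-dimethylformamide dimethyl acetal COC(OC)N(C)C
Why: Enaminone chromone synthesis: condensation of the methyl ketone with the amide acetal, then acid cleaves both MOM acetals and the freed ortho-phenol closes the pyranone by addition–elimination of dimethylamine.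

**Step 10**
Reactants: 25 2-bromophenol
Product: 28 (2-hydroxyphenyl)boronic acid, via lithium 2-lithiophenolate 26 (not isolated), via trimethoxyborate 27 (not isolated)
Conditions: n-BuLi (2.2 equiv), Et2O, −78 → 0 °C; B(OMe)3, −78 °C → rt; 1 M HCl
Reagents that add atoms: trimethyl borate COB(OC)OC; water O
Why: O-deprotonation and bromine–lithium exchange give the aryl dianion, which is borylated and hydrolysed to the boronic acid.

**Step 11**
Reactants: 24 7-hydroxy-5-methoxy-8-[(2R)-5-methyl-2-(prop-1-en-2-yl)hex-4-en-1-yl]-4H-chromen-4-one; 28 (2-hydroxyphenyl)boronic acid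
Product: 29 kushenol R
Conditions: [Rh(OH)((S,S)-Ph-bod*)]2 (2.5 mol %), 28 (3 equiv in portions), 1,4-dioxane/H2O 10:1, 50 °C
Reagents that add atoms: none
Why: Proposed new method: a base-free hydroxo-Rh(I)/chiral diene 1,4-arylation run with both partners unprotected, in which Rh–OH or Rh–OAr transmetalates with the boronic acid, the aryl–Rh adds to one face of C2=C3 under diene control to set 2S, and the new ortho-hydroxyl protonates the Rh oxa-π-allyl through a six-membered relay faster than ring-opening β-oxygen elimination, while the un-ionised 7-OH keeps the enone electrophilic; the closest known reaction is the Rh/chiral diene (Hayashi–Miyaura) asymmetric 1,4-addition of arylboronic acids to O-protected chromones under aqueous base.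

## Compound list

1 | resorcinol | Oc1cccc(O)c1 | starting material
2 | 1,3-bis(methoxymethoxy)benzene | COCOc1cccc(OCOC)c1 | intermediate
3 | 2-[3,5-bis(methoxymethoxy)phenyl]-4,4,5,5-tetramethyl-1,3,2-dioxaborolane | COCOc1cc(OCOC)cc(B2OC(C)(C)C(C)(C)O2)c1 | intermediate (not isolated)
4 | 3,5-bis(methoxymethoxy)phenol | COCOc1cc(O)cc(OCOC)c1 | intermediate
5 | 1-methoxy-3,5-bis(methoxymethoxy)benzene | COCOc1cc(OC)cc(OCOC)c1 | intermediate
6 | [4-methoxy-2,6-bis(methoxymethoxy)phenyl]lithium | [Li]c1c(OCOC)cc(OC)cc1OCOC | intermediate (not isolated)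
7 | lithium (bromomethyl)[4-methoxy-2,6-bis(methoxymethoxy)phenyl](pinacolato)borate | [Li+].COCOc1cc(OC)cc(OCOC)c1[B-]1(CBr)OC(C)(C)C(C)(C)O1 | intermediate (not isolated)
8 | 2-{[4-methoxy-2,6-bis(methoxymethoxy)phenyl]methyl}-4,4,5,5-tetramethyl-1,3,2-dioxaborolane | COCOc1cc(OC)cc(OCOC)c1CB1OC(C)(C)C(C)(C)O1 | intermediate
9 | 4-methylpent-3-en-1-ol | CC(C)=CCCO | starting material
10 | 4-methylpent-3-en-1-yl 2,4,6-triisopropylbenzoate | CC(C)=CCCOC(=O)c1c(C(C)C)cc(C(C)C)cc1C(C)C | intermediate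
11 | (S)-1-lithio-4-methylpent-3-en-1-yl 2,4,6-triisopropylbenzoate, as its (−)-sparteine complex | [Li][C@H](OC(=O)c1c(C(C)C)cc(C(C)C)cc1C(C)C)CC=C(C)C | intermediate (not isolated)
12 | lithium boronate complex of 8 with the (S)-carbenoid carbon (benzyl, pinacolato and the O-benzoyloxy-alkyl group on boron) | [Li+].COCOc1cc(OC)cc(OCOC)c1C[B-]1(OC(C)(C)C(C)(C)O1)[C@H](OC(=O)c1c(C(C)C)cc(C(C)C)cc1C(C)C)CC=C(C)C | intermediate (not isolated)
13 | 2-[(2R)-1-[4-methoxy-2,6-bis(methoxymethoxy)phenyl]-5-methylhex-4-en-2-yl]-4,4,5,5-tetramethyl-1,3,2-dioxaborolane | COCOc1cc(OC)cc(OCOC)c1C[C@@H](CC=C(C)C)B1OC(C)(C)C(C)(C)O1 | intermediate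
14 | 2-bromopropene | C=C(C)Br | starting material
15 | isopropenyllithium | [Li]C(C)=C | intermediate (not isolated)
16 | lithium isopropenyl boronate complex of 13 (R centre unchanged) | [Li+].C=C(C)[B-]1(OC(C)(C)C(C)(C)O1)[C@H](CC=C(C)C)Cc1c(OCOC)cc(OC)cc1OCOC | intermediate (not isolated)
17 | 2-[(3R)-1-iodo-3-{[4-methoxy-2,6-bis(methoxymethoxy)phenyl]methyl}-2,6-dimethylhept-5-en-2-yl]-4,4,5,5-tetramethyl-1,3,2-dioxaborolane (both epimers at the boron-bearing carbon) | ICC(C)(B1OC(C)(C)C(C)(C)O1)[C@H](CC=C(C)C)Cc1c(OCOC)cc(OC)cc1OCOC | intermediate (not isolated)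
18 | 5-methoxy-1,3-bis(methoxymethoxy)-2-[(2R)-5-methyl-2-(prop-1-en-2-yl)hex-4-en-1-yl]benzene | C=C(C)[C@H](CC=C(C)C)Cc1c(OCOC)cc(OC)cc1OCOC | intermediate
19 | N-methoxy-N-methylacetamide | CC(=O)N(C)OC | starting material
20 | aryllithium of 18, lithiated at the ring carbon between OMe and OMOM | C=C(C)[C@H](CC=C(C)C)Cc1c(OCOC)cc(OC)c([Li])c1OCOC | intermediate (not isolated)
21 | lithium alkoxide of the N-methoxy-N-methyl hemiaminal formed from 20 and 19 (both epimers at the carbinol carbon) | C=C(C)[C@H](CC=C(C)C)Cc1c(OCOC)cc(OC)c(C(C)(O[Li])N(C)OC)c1OCOC | intermediate (not isolated)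
22 | 1-{6-methoxy-2,4-bis(methoxymethoxy)-3-[(2R)-5-methyl-2-(prop-1-en-2-yl)hex-4-en-1-yl]phenyl}ethan-1-one | C=C(C)[C@H](CC=C(C)C)Cc1c(OCOC)cc(OC)c(C(C)=O)c1OCOC | intermediate
23 | (E)-3-(dimethylamino)-1-{6-methoxy-2,4-bis(methoxymethoxy)-3-[(2R)-5-methyl-2-(prop-1-en-2-yl)hex-4-en-1-yl]phenyl}prop-2-en-1-one | C=C(C)[C@H](CC=C(C)C)Cc1c(OCOC)cc(OC)c(C(=O)/C=C/N(C)C)c1OCOC | intermediate (not isolated)
24 | 7-hydroxy-5-methoxy-8-[(2R)-5-methyl-2-(prop-1-en-2-yl)hex-4-en-1-yl]-4H-chromen-4-one | C=C(C)[C@H](CC=C(C)C)Cc1c(O)cc(OC)c2c1OC=CC2=O | intermediate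
25 | 2-bromophenol | Oc1ccccc1Br | starting material
26 | lithium 2-lithiophenolate | [Li]Oc1ccccc1[Li] | intermediate (not isolated)
27 | lithium trimethoxy(2-lithiooxyphenyl)borate | [Li+].[Li]Oc1ccccc1[B-](OC)(OC)OC | intermediate (not isolated)
28 | (2-hydroxyphenyl)boronic acid | OB(O)c1ccccc1O | intermediate
29 | kushenol R, (2S)-7-hydroxy-2-(2-hydroxyphenyl)-5-methoxy-8-[(2R)-5-methyl-2-(prop-1-en-2-yl)hex-4-en-1-yl]-2,3-dihydro-4H-chromen-4-one | C=C(C)[C@H](CC=C(C)C)Cc1c(O)cc(OC)c2c1O[C@H](c1ccccc1O)CC2=O | target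

## Step count and risks

Total steps: 11. Longest linear sequence: 9 (steps 1, 2, 3, 4, 6, 7, 8, 9, 11); steps 5 and 10 are one-step branches.

**Step 11 (the proposed new step).** The free ortho-hydroxyl may speed protodeboronation of 28, and the free 7-OH may slow the addition. The fallback uses known chemistry, sets out from 24 and comes back at 29. Compound 24 is re-protected with MOMCl and i-Pr2NEt to give 5-methoxy-7-(methoxymethoxy)-8-[(2R)-5-methyl-2-(prop-1-en-2-yl)hex-4-en-1-yl]-4H-chromen-4-one F1. Phenol is converted with NaH and MOMCl into (methoxymethoxy)benzene F2, which is ortho-lithiated with n-BuLi/TMEDA to [2-(methoxymethoxy)phenyl]lithium F3 and borylated with B(OMe)3 and hydrolysed to [2-(methoxymethoxy)phenyl]boronic acid F4. The established Rh/(S,S)-Ph-bod* 1,4-arylation of the O-protected chromone (cat. KOH, dioxane/H2O) then gives (2S)-5-methoxy-7-(methoxymethoxy)-2-[2-(methoxymethoxy)phenyl]-8-[(2R)-5-methyl-2-(prop-1-en-2-yl)hex-4-en-1-yl]-2,3-dihydro-4H-chromen-4-one F5, and 3 M HCl in MeOH at 40 °C releases 29.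

**Step 6.** Lithiation of the homoallylic benzoate, or the 1,2-shift of the hindered electron-rich benzyl group, may be slow or give a lower enantiomer ratio. The fallback sets out from 8 and comes back at 13. Vinyllithium is added to 8 to give lithium ethenyl{[4-methoxy-2,6-bis(methoxymethoxy)phenyl]methyl}(pinacolato)borate F6. A Pd(OAc)2/MandyPhos-catalysed conjunctive cross-coupling with 1-bromo-2-methylprop-1-ene (NaOTf, THF, 60 °C) then lets the alkenyl-palladium electrophile trigger the 1,2-shift of the benzyl group and gives 13 directly. The MandyPhos antipode is chosen by oxidising a sample to the carbinol and assigning it.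

**Step 9.** The acid that removes the MOM groups can also cyclise the new 7-OH onto the lavandulyl alkenes. The fallback sets out from 22 and comes back at 24. Both MOM groups are first removed under near-neutral conditions (ZnBr2, n-PrSH, CH2Cl2, 0 °C, 10 min) to give 1-{2,4-dihydroxy-6-methoxy-3-[(2R)-5-methyl-2-(prop-1-en-2-yl)hex-4-en-1-yl]phenyl}ethan-1-one F7. Claisen formylation under base (NaH, ethyl formate, THF) gives 2,7-dihydroxy-5-methoxy-8-[(2R)-5-methyl-2-(prop-1-en-2-yl)hex-4-en-1-yl]-2,3-dihydro-4H-chromen-4-one F8, which loses water on brief warming in acetic acid to give 24.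

## Further compounds

F1 | step 11 | 5-methoxy-7-(methoxymethoxy)-8-[(2R)-5-methyl-2-(prop-1-en-2-yl)hex-4-en-1-yl]-4H-chromen-4-one | C=C(C)[C@H](CC=C(C)C)Cc1c(OCOC)cc(OC)c2c1OC=CC2=O
F2 | step 11 | (methoxymethoxy)benzene | COCOc1ccccc1
F3 | step 11 | [2-(methoxymethoxy)phenyl]lithium | COCOc1ccccc1[Li]
F4 | step 11 | [2-(methoxymethoxy)phenyl]boronic acid | COCOc1ccccc1B(O)O
F5 | step 11 | (2S)-5-methoxy-7-(methoxymethoxy)-2-[2-(methoxymethoxy)phenyl]-8-[(2R)-5-methyl-2-(prop-1-en-2-yl)hex-4-en-1-yl]-2,3-dihydro-4H-chromen-4-one | C=C(C)[C@H](CC=C(C)C)Cc1c(OCOC)cc(OC)c2c1O[C@H](c1ccccc1OCOC)CC2=O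
F6 | step 6 | lithium ethenyl{[4-methoxy-2,6-bis(methoxymethoxy)phenyl]methyl}(pinacolato)borate | [Li+].C=C[B-]1(Cc2c(OCOC)cc(OC)cc2OCOC)OC(C)(C)C(C)(C)O1
F7 | step 9 | 1-{2,4-dihydroxy-6-methoxy-3-[(2R)-5-methyl-2-(prop-1-en-2-yl)hex-4-en-1-yl]phenyl}ethan-1-one | C=C(C)[C@H](CC=C(C)C)Cc1c(O)cc(OC)c(C(C)=O)c1O
F8 | step 9 | 2,7-dihydroxy-5-methoxy-8-[(2R)-5-methyl-2-(prop-1-en-2-yl)hex-4-en-1-yl]-2,3-dihydro-4H-chromen-4-one (both epimers at C2) | C=C(C)[C@H](CC=C(C)C)Cc1c(O)cc(OC)c2c1OC(O)CC2=O
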